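**Plan**

- Ring numbering used below: C1 is the dienone carbonyl carbon, C2/C6 and C3/C5 are the ring CH pairs, C4 is the ring carbon that carries the exocyclic diarylmethylidene carbon (Cx).
- Retrosynthesis: cut C3–C4 (ring closure), then C5–C6, which leads to a tertiary 1,1-diarylprop-2-yn-1-ol and trans-1-methoxy-3-(trimethylsilyloxy)buta-1,3-diene; then cut the ethynyl–carbinol bond, the aryl–carbonyl bond of the diaryl ketone, the biaryl bond and the aryl–alkyne bond of the central benzene ring.
- Enabling feature: C4 bears no hydrogen and only the C4=Cx double bond, so it can be the central carbon of a 1,1-diarylallene (nucleophilic at C4, charge taken up by the doubly benzylic Cx). O=C1–C2=C3–OMe is a vinylogous ester whose C3 becomes an oxocarbenium carbon on O-silylation. Closure of C3–C4 and loss of methanol give the quinone methide at its final oxidation level, with no phenol protecting group and no oxidation on that ring.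
- Forward order: the central benzene ring is functionalised from 4-bromo-2-hydroxybenzaldehyde (lithiation between O and Br, ketone, Suzuki, triflate, Sonogashira); then ethynyl addition, C5–C6 by attack of the silyloxydiene on the propargylic cation at its alkyne terminus, C3–C4 ring closure, global desilylation. The dienone ring is the only ring made.
- Stereochemistry: the target has no stereocentre and its exocyclic alkene carries two identical ring arms; the racemic carbinol centres and the racemic allene axis formed on the way are destroyed.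

Key step: step 16

Remark on the chemistry: the open para-quinone methide drawn for the target is taken as its stable form after neutral work-up (a hydrate at Cx would lose water again).

Shorthand in names: TIPS = triisopropylsilyl; TBS = tert-butyldimethylsilyl; "fragment C" = 6-{2,4-bis[(TIPS)oxy]phenyl}-3-{[(TBS)oxy]methyl}-2-({4-[(TIPS)oxy]phenyl}ethynyl)phenyl.

**Route**

Step 1
Reactants: 1 4-bromo-2-hydroxybenzaldehyde
Product: 2 5-bromo-2-(hydroxymethyl)phenol
Conditions: NaBH4, MeOH, 0 °C
Reagents that add atoms: none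
Why: Chemoselective NaBH4 reduction of the aldehyde, which leaves the aryl bromide and the phenol untouched.

Step 2
Reactants: 2 5-bromo-2-(hydroxymethyl)phenol
Product: 3 7-bromo-2,2-dimethyl-4H-1,3-benzodioxine
Conditions: 2,2-dimethoxypropane, TsOH·H2O (cat.), acetone, rt
Reagents that add atoms: 2,2-dimethoxypropane, COC(C)(C)OC
Why: Acid-catalysed transacetalisation ties the phenol and the benzylic alcohol into a six-membered isopropylidene acetal, masking both and leaving an ether-type oxygen as ortho director.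

Step 3
Reactants: 4 4-hydroxybenzaldehyde
Product: 5 4-[(TIPS)oxy]benzaldehyde
Conditions: TIPSCl, imidazole, DMF, rt
Reagents that add atoms: chlorotriisopropylsilane, CC(C)[Si](Cl)(C(C)C)C(C)C
Why: Standard silylation of a phenol gives an aryl silyl ether that tolerates organolithium, palladium and mild acid steps.

Step 4
Reactants: 3 7-bromo-2,2-dimethyl-4H-1,3-benzodioxine; 5 4-[(TIPS)oxy]benzaldehyde
Product: 7 rac-(7-bromo-2,2-dimethyl-4H-1,3-benzodioxin-8-yl){4-[(TIPS)oxy]phenyl}methanol, via aryllithium 6 (not isolated)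
Conditions: LDA, THF, −78 °C; then 5, −78 °C; aq. NH4Cl
Reagents that add atoms: lithium diisopropylamide, [Li+].CC(C)[N-]C(C)C (lithium is carried only by intermediate 6)
Why: Directed ortho-metalation with the amide base, which does not exchange the bromide, occurs at C8, the only position flanked by the acetal oxygen and bromine, and the aryllithium adds to the aldehyde at −78 °C before LiBr loss to an aryne sets in; the racemic carbinol centre is removed in step 5.

Step 5
Reactants: 7 rac-(7-bromo-2,2-dimethyl-4H-1,3-benzodioxin-8-yl){4-[(TIPS)oxy]phenyl}methanol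
Product: 8 (7-bromo-2,2-dimethyl-4H-1,3-benzodioxin-8-yl){4-[(TIPS)oxy]phenyl}methanone
Conditions: Dess–Martin periodinane, CH2Cl2, rt
Reagents that add atoms: none
Why: Dess–Martin oxidation of a benzhydrol to the diaryl ketone, with no other oxidisable group present.

Step 6
Reactants: 9 4-bromobenzene-1,3-diol
Product: 10 1-bromo-2,4-bis[(TIPS)oxy]benzene
Conditions: TIPSCl, imidazole, DMF, 40 °C
Reagents that add atoms: chlorotriisopropylsilane, CC(C)[Si](Cl)(C(C)C)C(C)C
Why: Double silylation of the two phenols under standard imidazole conditions.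

Step 7
Reactants: 10 1-bromo-2,4-bis[(TIPS)oxy]benzene
Product: 11 2-{2,4-bis[(TIPS)oxy]phenyl}-4,4,5,5-tetramethyl-1,3,2-dioxaborolane
Conditions: B2pin2, PdCl2(dppf) (cat.), KOAc, 1,4-dioxane, 90 °C
Reagents that add atoms: bis(pinacolato)diboron, CC1(C)OB(B2OC(C)(C)C(C)(C)O2)OC1(C)C
Why: Miyaura borylation of the aryl bromide, which avoids an ortho-silyloxy aryllithium that could suffer silyl migration from oxygen to carbon.

Step 8
Reactants: 8 (7-bromo-2,2-dimethyl-4H-1,3-benzodioxin-8-yl){4-[(TIPS)oxy]phenyl}methanone; 11 2-{2,4-bis[(TIPS)oxy]phenyl}-4,4,5,5-tetramethyl-1,3,2-dioxaborolane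
Product: 12 (7-{2,4-bis[(TIPS)oxy]phenyl}-2,2-dimethyl-4H-1,3-benzodioxin-8-yl){4-[(TIPS)oxy]phenyl}methanone
Conditions: Pd(OAc)2 (cat.), SPhos, K3PO4, toluene/H2O, 80 °C
Reagents that add atoms: none
Why: Suzuki–Miyaura coupling in which the bromide is activated by the ortho aroyl group and the biaryl phosphine tolerates one ortho substituent on each partner.

Step 9
Reactants: 12 (7-{2,4-bis[(TIPS)oxy]phenyl}-2,2-dimethyl-4H-1,3-benzodioxin-8-yl){4-[(TIPS)oxy]phenyl}methanone
Product: 13 (6-{2,4-bis[(TIPS)oxy]phenyl}-2-hydroxy-3-(hydroxymethyl)phenyl){4-[(TIPS)oxy]phenyl}methanone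
Conditions: AcOH/THF/H2O, 60 °C
Reagents that add atoms: none
Why: Mild acid hydrolysis of the isopropylidene acetal frees the phenol and the benzylic alcohol, while aryl triisopropylsilyl ethers are stable to aqueous acetic acid.

Step 10
Reactants: 13 (6-{2,4-bis[(TIPS)oxy]phenyl}-2-hydroxy-3-(hydroxymethyl)phenyl){4-[(TIPS)oxy]phenyl}methanone
Product: 14 3-{2,4-bis[(TIPS)oxy]phenyl}-6-(hydroxymethyl)-2-{4-[(TIPS)oxy]benzoyl}phenyl trifluoromethanesulfonate
Conditions: PhNTf2, Et3N, DMAP (cat.), CH2Cl2, 0 °C to rt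
Reagents that add atoms: N-phenylbis(trifluoromethanesulfonimide), O=S(=O)(N(c1ccccc1)S(=O)(=O)C(F)(F)F)C(F)(F)F
Why: Phenoxide-selective triflation, since this mild triflyl donor sulfonylates the only free phenol and not the aliphatic alcohol under amine base.

Step 11
Reactants: 14 3-{2,4-bis[(TIPS)oxy]phenyl}-6-(hydroxymethyl)-2-{4-[(TIPS)oxy]benzoyl}phenyl trifluoromethanesulfonate
Product: 15 3-{2,4-bis[(TIPS)oxy]phenyl}-6-{[(TBS)oxy]methyl}-2-{4-[(TIPS)oxy]benzoyl}phenyl trifluoromethanesulfonate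
Conditions: TBSCl, imidazole, CH2Cl2, rt
Reagents that add atoms: tert-butylchlorodimethylsilane, CC(C)(C)[Si](C)(C)Cl
Why: Silylation of the primary benzylic alcohol, so that no free hydroxyl sits next to the future alkyne (no cycloisomerisation) or meets the later cation chemistry.

Step 12
Reactants: 16 4-ethynylphenol
Product: 17 (4-ethynylphenoxy)triisopropylsilane
Conditions: TIPSCl, imidazole, DMF, rt
Reagents that add atoms: chlorotriisopropylsilane, CC(C)[Si](Cl)(C(C)C)C(C)C
Why: Standard phenol silylation that leaves the terminal alkyne free for coupling.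

Step 13
Reactants: 15 3-{2,4-bis[(TIPS)oxy]phenyl}-6-{[(TBS)oxy]methyl}-2-{4-[(TIPS)oxy]benzoyl}phenyl trifluoromethanesulfonate; 17 (4-ethynylphenoxy)triisopropylsilane
Product: 18 (fragment C){4-[(TIPS)oxy]phenyl}methanone
Conditions: PdCl2(PPh3)2 (cat.), CuI (cat.), Et3N, DMF, 70 °C
Reagents that add atoms: none
Why: Sonogashira coupling of an aryl triflate activated by the ortho ketone, in which the slim linear alkyne tolerates the two ortho substituents.

Step 14
Reactants: 18 (fragment C){4-[(TIPS)oxy]phenyl}methanone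
Product: 19 rac-1-(fragment C)-1-{4-[(TIPS)oxy]phenyl}prop-2-yn-1-ol
Conditions: ethynylmagnesium bromide, THF, 0 °C to rt; aq. NH4Cl
Reagents that add atoms: ethynylmagnesium bromide, C#C[Mg]Br
Why: 1,2-Addition of the small ethynyl Grignard reagent to a non-enolisable diaryl ketone, approached from the side of the slim alkynyl neighbour, gives the racemic tertiary propargylic alcohol, whose centre disappears in step 15.

Step 15
Reactants: 19 rac-1-(fragment C)-1-{4-[(TIPS)oxy]phenyl}prop-2-yn-1-ol; 20 trans-1-methoxy-3-(trimethylsilyloxy)buta-1,3-diene (Danishefsky's diene)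
Product: 21 (1E)-7-(fragment C)-1-methoxy-7-{4-[(TIPS)oxy]phenyl}hepta-1,5,6-trien-3-one (racemic allene axis)
Conditions: 20 (2 equiv), TMSOTf (10 mol %), CH2Cl2, −78 °C; then Et3N, aq. NaHCO3
Reagents that add atoms: none
Why: Lewis-acid ionisation of the tertiary diaryl propargylic alcohol (SN1-type propargylic substitution with transposition) and Mukaiyama-type attack of the terminal CH2 of the silyloxydiene at the unhindered alkyne terminus, the carbinol carbon being shielded by the 2,6-disubstituted ring, should give the β-allenyl ketone with the vinylogous methyl ester intact.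

Step 16
Reactants: 21 (1E)-7-(fragment C)-1-methoxy-7-{4-[(TIPS)oxy]phenyl}hepta-1,5,6-trien-3-one
Product: 23 4-{(fragment C){4-[(TIPS)oxy]phenyl}methylidene}cyclohexa-2,5-dien-1-one, via silyl dienol ether 22 (not isolated)
Conditions: TMSOTf (1.2 equiv), 2,6-di-tert-butyl-4-methylpyridine, CH2Cl2, −78 to 0 °C; aq. NaHCO3
Reagents that add atoms: trimethylsilyl trifluoromethanesulfonate, C[Si](C)(C)OS(=O)(=O)C(F)(F)F (silicon is carried only by intermediate 22)
Why: Proposed new method: O-silylation of the vinylogous ester carbonyl of 21 gives a 1-methoxy-3-silyloxyallyl cation whose methoxy-bearing terminus C3 lies five atoms from the central allene carbon C4, and C4 attacks C3 through the π bond it shares with Cx, so that the charge lands on Cx, stabilised by the 4-silyloxyphenyl ring and, after bond rotation, by the remaining C4=C5 bond, after which the hindered pyridine removes a proton from C6 to give silyl dienol ether 22 (should enolisation towards C6 come first, the same bond would close by disrotatory 6π-electrocyclisation of the resulting 3-silyloxyhexatriene with an allene terminus, again giving 22). Silyl-triflate-assisted loss of the C3 methoxy group as MeOSiMe3 then aromatises the ring to the O-silyl trityl cation, and desilylation by triflate releases quinone methide 23 with regeneration of the silyl triflate. The closest known reaction types are Prins-type cyclisations of allenes onto oxocarbenium ions, the enolisation/6π-electrocyclisation/aromatisation of β-allenyl carbonyl compounds made by propargyl Claisen rearrangement, and the methanol-eliminating aromatisation that ends benzannulations with Danishefsky's diene. The six-membered ring closes in the 6-exo-trig mode at the O-methyl oxocarbenium carbon (6-endo with respect to the enone C=C from which it derives), the allene reacting through its central carbon. No stereocentre is formed in 23, whose exocyclic alkene carries two identical ring arms, and the racemic allene axis of 21 and the C3 centre of 22 are erased. The step needs C–C closure to beat prototropic shift of the allene into conjugation with the ketone, attack of the carbonyl oxygen on the allene, and capture of the Cx cation by the neighbouring silyloxy oxygen or alkyne: the aprotic silyl Lewis acid with a non-nucleophilic base leaves no proton source for the shift, only the C4-to-C3 union gives a six-membered ring with the charge on doubly benzylic Cx, and proton loss followed by aromatisation makes the desired path irreversible.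

Step 17
Reactants: 23 4-{(fragment C){4-[(TIPS)oxy]phenyl}methylidene}cyclohexa-2,5-dien-1-one
Product: 24 Selaginellin F
Conditions: TBAF, AcOH, THF, 0 °C to rt
Reagents that add atoms: none
Why: Fluoride cleavage of all five silyl ethers under acetic acid buffering, which keeps the benzylic alkoxide from adding to the ortho alkyne, while the quinone methide and the diarylalkyne are inert to buffered fluoride.

**Compound list**

1 | 4-bromo-2-hydroxybenzaldehyde | O=Cc1ccc(Br)cc1O | starting material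
2 | 5-bromo-2-(hydroxymethyl)phenol | OCc1ccc(Br)cc1O | intermediate
3 | 7-bromo-2,2-dimethyl-4H-1,3-benzodioxine | CC1(C)OCc2ccc(Br)cc2O1 | intermediate
4 | 4-hydroxybenzaldehyde | O=Cc1ccc(O)cc1 | starting material
5 | 4-[(triisopropylsilyl)oxy]benzaldehyde | O=Cc1ccc(O[Si](C(C)C)(C(C)C)C(C)C)cc1 | intermediate
6 | (7-bromo-2,2-dimethyl-4H-1,3-benzodioxin-8-yl)lithium | CC1(C)OCc2ccc(Br)c([Li])c2O1 | intermediate
7 | rac-(7-bromo-2,2-dimethyl-4H-1,3-benzodioxin-8-yl){4-[(triisopropylsilyl)oxy]phenyl}methanol | CC1(C)OCc2ccc(Br)c(C(O)c3ccc(O[Si](C(C)C)(C(C)C)C(C)C)cc3)c2O1 | intermediate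
8 | (7-bromo-2,2-dimethyl-4H-1,3-benzodioxin-8-yl){4-[(triisopropylsilyl)oxy]phenyl}methanone | CC1(C)OCc2ccc(Br)c(C(=O)c3ccc(O[Si](C(C)C)(C(C)C)C(C)C)cc3)c2O1 | intermediate
9 | 4-bromobenzene-1,3-diol | Oc1ccc(Br)c(O)c1 | starting material
10 | 1-bromo-2,4-bis[(triisopropylsilyl)oxy]benzene | Brc1ccc(O[Si](C(C)C)(C(C)C)C(C)C)cc1O[Si](C(C)C)(C(C)C)C(C)C | intermediate
11 | 2-{2,4-bis[(triisopropylsilyl)oxy]phenyl}-4,4,5,5-tetramethyl-1,3,2-dioxaborolane | CC1(C)OB(c2ccc(O[Si](C(C)C)(C(C)C)C(C)C)cc2O[Si](C(C)C)(C(C)C)C(C)C)OC1(C)C | intermediate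
12 | (7-{2,4-bis[(triisopropylsilyl)oxy]phenyl}-2,2-dimethyl-4H-1,3-benzodioxin-8-yl){4-[(triisopropylsilyl)oxy]phenyl}methanone | CC1(C)OCc2ccc(-c3ccc(O[Si](C(C)C)(C(C)C)C(C)C)cc3O[Si](C(C)C)(C(C)C)C(C)C)c(C(=O)c3ccc(O[Si](C(C)C)(C(C)C)C(C)C)cc3)c2O1 | intermediate
13 | (6-{2,4-bis[(triisopropylsilyl)oxy]phenyl}-2-hydroxy-3-(hydroxymethyl)phenyl){4-[(triisopropylsilyl)oxy]phenyl}methanone | OCc1ccc(-c2ccc(O[Si](C(C)C)(C(C)C)C(C)C)cc2O[Si](C(C)C)(C(C)C)C(C)C)c(C(=O)c2ccc(O[Si](C(C)C)(C(C)C)C(C)C)cc2)c1O | intermediate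
14 | 3-{2,4-bis[(triisopropylsilyl)oxy]phenyl}-6-(hydroxymethyl)-2-{4-[(triisopropylsilyl)oxy]benzoyl}phenyl trifluoromethanesulfonate | OCc1ccc(-c2ccc(O[Si](C(C)C)(C(C)C)C(C)C)cc2O[Si](C(C)C)(C(C)C)C(C)C)c(C(=O)c2ccc(O[Si](C(C)C)(C(C)C)C(C)C)cc2)c1OS(=O)(=O)C(F)(F)F | intermediate
15 | 3-{2,4-bis[(triisopropylsilyl)oxy]phenyl}-6-{[(tert-butyldimethylsilyl)oxy]methyl}-2-{4-[(triisopropylsilyl)oxy]benzoyl}phenyl trifluoromethanesulfonate | CC(C)(C)[Si](C)(C)OCc1ccc(-c2ccc(O[Si](C(C)C)(C(C)C)C(C)C)cc2O[Si](C(C)C)(C(C)C)C(C)C)c(C(=O)c2ccc(O[Si](C(C)C)(C(C)C)C(C)C)cc2)c1OS(=O)(=O)C(F)(F)F | intermediate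
16 | 4-ethynylphenol | C#Cc1ccc(O)cc1 | starting material
17 | (4-ethynylphenoxy)triisopropylsilane | C#Cc1ccc(O[Si](C(C)C)(C(C)C)C(C)C)cc1 | intermediate
18 | (fragment C){4-[(triisopropylsilyl)oxy]phenyl}methanone | O=C(c1ccc(O[Si](C(C)C)(C(C)C)C(C)C)cc1)c1c(-c2ccc(O[Si](C(C)C)(C(C)C)C(C)C)cc2O[Si](C(C)C)(C(C)C)C(C)C)ccc(CO[Si](C)(C)C(C)(C)C)c1C#Cc1ccc(O[Si](C(C)C)(C(C)C)C(C)C)cc1 | intermediate
19 | rac-1-(fragment C)-1-{4-[(triisopropylsilyl)oxy]phenyl}prop-2-yn-1-ol | C#CC(O)(c1ccc(O[Si](C(C)C)(C(C)C)C(C)C)cc1)c1c(-c2ccc(O[Si](C(C)C)(C(C)C)C(C)C)cc2O[Si](C(C)C)(C(C)C)C(C)C)ccc(CO[Si](C)(C)C(C)(C)C)c1C#Cc1ccc(O[Si](C(C)C)(C(C)C)C(C)C)cc1 | intermediate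
20 | trans-1-methoxy-3-(trimethylsilyloxy)buta-1,3-diene | CO/C=C/C(=C)O[Si](C)(C)C | starting material
21 | (1E)-7-(fragment C)-1-methoxy-7-{4-[(triisopropylsilyl)oxy]phenyl}hepta-1,5,6-trien-3-one, racemic allene | CO/C=C/C(=O)CC=C=C(c1ccc(O[Si](C(C)C)(C(C)C)C(C)C)cc1)c1c(-c2ccc(O[Si](C(C)C)(C(C)C)C(C)C)cc2O[Si](C(C)C)(C(C)C)C(C)C)ccc(CO[Si](C)(C)C(C)(C)C)c1C#Cc1ccc(O[Si](C(C)C)(C(C)C)C(C)C)cc1 | intermediate
22 | rac-[(4-{(fragment C){4-[(triisopropylsilyl)oxy]phenyl}methylidene}-3-methoxycyclohexa-1,5-dien-1-yl)oxy]trimethylsilane | COC1C=C(O[Si](C)(C)C)C=CC1=C(c1ccc(O[Si](C(C)C)(C(C)C)C(C)C)cc1)c1c(-c2ccc(O[Si](C(C)C)(C(C)C)C(C)C)cc2O[Si](C(C)C)(C(C)C)C(C)C)ccc(CO[Si](C)(C)C(C)(C)C)c1C#Cc1ccc(O[Si](C(C)C)(C(C)C)C(C)C)cc1 | intermediate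
23 | 4-{(fragment C){4-[(triisopropylsilyl)oxy]phenyl}methylidene}cyclohexa-2,5-dien-1-one | O=C1C=CC(=C(c2ccc(O[Si](C(C)C)(C(C)C)C(C)C)cc2)c2c(-c3ccc(O[Si](C(C)C)(C(C)C)C(C)C)cc3O[Si](C(C)C)(C(C)C)C(C)C)ccc(CO[Si](C)(C)C(C)(C)C)c2C#Cc2ccc(O[Si](C(C)C)(C(C)C)C(C)C)cc2)C=C1 | intermediate
24 | Selaginellin F, 4-{[6-(2,4-dihydroxyphenyl)-3-(hydroxymethyl)-2-[(4-hydroxyphenyl)ethynyl]phenyl](4-hydroxyphenyl)methylidene}cyclohexa-2,5-dien-1-one | O=C1C=CC(=C(c2ccc(O)cc2)c2c(-c3ccc(O)cc3O)ccc(CO)c2C#Cc2ccc(O)cc2)C=C1 | target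

**Totals**

Total step count: 17. Longest linear sequence: 13 steps (steps 1, 2, 4, 5, 8, 9, 10, 11, 13, 14, 15, 16, 17).

**Steps most likely to fail**

1. Step 16 (the labelled step). The closure may lose to prototropic shift of the allene into conjugation with the ketone, to attack of oxygen on the allene, or to capture of the Cx cation by the neighbouring silyloxy group before proton loss. Fallback by known chemistry, setting out from ketone 18: {4-[(triisopropylsilyl)oxy]phenyl}lithium F1, made from commercial (4-bromophenoxy)triisopropylsilane and n-BuLi in THF at −78 °C, is added to 18 to give the triaryl carbinol F2. TBAF/AcOH in THF followed by a dilute acid wash removes the silyl groups and dehydrates the 4-hydroxytrityl alcohol, so that the route is re-entered at 24 and steps 14 to 17 are bypassed.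

2. Step 15. The nucleophile may attack the carbinol carbon instead of the alkyne terminus, the cation may rearrange by the Meyer–Schuster path or be captured within the molecule, or the acid-sensitive diene may be desilylated before C–C bond formation. Fallback, setting out from 19: Eschenmoser–Claisen rearrangement with N,N-dimethylacetamide dimethyl acetal (xylene, 140 °C) forms the C5–C6 bond by a [3,3] shift through the alkyne terminus under neutral conditions and gives the β-allenyl amide F3. (Z)-(2-Ethoxyvinyl)lithium F4, made from (Z)-1-bromo-2-ethoxyethene and n-BuLi in THF at −78 °C, converts the amide into the (Z)-β-ethoxy enone F5, the ethyl analogue of 21. Under the conditions of step 16, F5 loses EtOSiMe3 and the route is re-entered at 23.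

3. Step 8. Protodeboronation of the electron-rich ortho-silyloxy boronate may outrun transmetalation next to the aroyl group. Fallback with reversed polarity, setting out from 8: Miyaura borylation (B2pin2, PdCl2(dppf), KOAc, 1,4-dioxane) gives the ketone-bearing boronate F6, which is coupled with bromide 10 (Pd(OAc)2, SPhos, K3PO4, toluene/H2O) and comes back to the route at 12.

Further compounds
F1 | step 16 | {4-[(triisopropylsilyl)oxy]phenyl}lithium | [Li]c1ccc(O[Si](C(C)C)(C(C)C)C(C)C)cc1
F2 | step 16 | (fragment C)bis{4-[(triisopropylsilyl)oxy]phenyl}methanol | OC(c1ccc(O[Si](C(C)C)(C(C)C)C(C)C)cc1)(c1ccc(O[Si](C(C)C)(C(C)C)C(C)C)cc1)c1c(-c2ccc(O[Si](C(C)C)(C(C)C)C(C)C)cc2O[Si](C(C)C)(C(C)C)C(C)C)ccc(CO[Si](C)(C)C(C)(C)C)c1C#Cc1ccc(O[Si](C(C)C)(C(C)C)C(C)C)cc1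
F3 | step 15 | 5-(fragment C)-N,N-dimethyl-5-{4-[(triisopropylsilyl)oxy]phenyl}penta-3,4-dienamide, racemic allene | CN(C)C(=O)CC=C=C(c1ccc(O[Si](C(C)C)(C(C)C)C(C)C)cc1)c1c(-c2ccc(O[Si](C(C)C)(C(C)C)C(C)C)cc2O[Si](C(C)C)(C(C)C)C(C)C)ccc(CO[Si](C)(C)C(C)(C)C)c1C#Cc1ccc(O[Si](C(C)C)(C(C)C)C(C)C)cc1
F4 | step 15 | (Z)-(2-ethoxyvinyl)lithium | [Li]/C=C\OCC
F5 | step 15 | (1Z)-1-ethoxy-7-(fragment C)-7-{4-[(triisopropylsilyl)oxy]phenyl}hepta-1,5,6-trien-3-one, racemic allene | CCO/C=C\C(=O)CC=C=C(c1ccc(O[Si](C(C)C)(C(C)C)C(C)C)cc1)c1c(-c2ccc(O[Si](C(C)C)(C(C)C)C(C)C)cc2O[Si](C(C)C)(C(C)C)C(C)C)ccc(CO[Si](C)(C)C(C)(C)C)c1C#Cc1ccc(O[Si](C(C)C)(C(C)C)C(C)C)cc1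
F6 | step 8 | [2,2-dimethyl-7-(4,4,5,5-tetramethyl-1,3,2-dioxaborolan-2-yl)-4H-1,3-benzodioxin-8-yl]{4-[(triisopropylsilyl)oxy]phenyl}methanone | CC1(C)OCc2ccc(B3OC(C)(C)C(C)(C)O3)c(C(=O)c3ccc(O[Si](C(C)C)(C(C)C)C(C)C)cc3)c2O1
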